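**Late end.** I started from the late end of the two earlier runs, where the target readings had stopped falling, and asked what fraction of the charge stays target.

| flask | starting material | remark | time |
|---|---|---|---|
| maple | 0.034 M | run made earlier |  |
| larch | 0.075 M | run made earlier |  |
| flask | 0.050 M |  | 25 h |

| run | time / h | target / % | starting material / % |
|---|---|---|---|
| maple | 0.333 | 7.9 | 63.4 |
| maple | 1.00 | 22.8 | 38.7 |
| maple | 3.00 | 15.4 | 9.5 |
| maple | 8.00 | 4.6 | 0 |
| maple | 25.0 | 5.7 | 1.2 |
| larch | 0.333 | 9.1 | 60.9 |
| larch | 1.00 | 24.4 | 34.5 |
| larch | 3.00 | 15.9 | 10.9 |
| larch | 8.00 | 6.4 | 0.6 |
| larch | 25.0 | 7.7 | 1.0 |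

(scatter of a reading: 1 percentage point)

* the moment within 25 h at which there is most target
* the amount of target, in percent of the starting material charged, at that time
* the first time at which target reaches 7.4%, in the same percent

- a reading or a percentage of target counts all its forms, free or not
- a reading of starting material is of its free form alone

**Two ways.** One way to that fraction was the mean of the maple and larch readings at 8.00 h, 5.50%. The other was the same mean at 25.0 h, 6.70%. They parted by 1.2 percentage points, which looks like a slow rise, but a difference of two such means scatters by 1 point. Starting material also read just 0% in maple and 0.6% in larch at 8.00 h, so I took the rise for scatter. Their mean, 6.10%, is my late plateau share, the fraction of the charge still target at late times; its standard error is 0.5 points.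

**My commitment.** For the flask, whose charge lies between those of the two runs, I froze that share. It stands 1.3 points below the 7.40% asked for, so I expected target in the flask to cross that amount on the way up and to lie under it late. The larch reading of 7.7% at 25.0 h lies above it by 0.3 points, inside the scatter. Both runs already read above that amount at 0.333 h.

**The forecast.** It gave most target, 25%, at 1.3 h, and the amount asked for at 0.3 h, and it described a late plateau “that creeps upward”; I held mine flat, and there we differ.

**The flask.** It gave 24.5% at 1.27 h and reached the amount at 0.277 h.

    starting material ⇌ intermediate A (K = 0.730, k = 0.0310 min⁻¹)
    intermediate A → intermediate B (k = 8.40 × 10⁻⁴ min⁻¹)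
    intermediate A → target (k = 0.0330 min⁻¹)
    intermediate B ⇌ intermediate C (K = 1.00, k = 0.00420 min⁻¹)
    starting material + target ⇌ idle adduct, settled at all times (K = 17.0 L mol⁻¹)
    target ⇌ isomer of the product (K = 17.0, k = 0.0270 min⁻¹)

**Why flat.** The flask held 5.44% target at 12.5 h; at 25.0 h it held 5.42%, all forms counted, beside 92.1% isomer of the product, 0.68 points under my share as read, 6.10%, and below the 7.40% asked for: thermodynamic control after a kinetic peak. The path between target and isomer of the product was the largest single effect on the highest amount of target: the run without it peaks at 97.5% against 24.5%. That step alone has a relaxation half-life, both ways together, of 0.404 h, short against the 25 h allowed. The neighbour flask charged with 0.20 M peaked at 29.2% and ended at 5.42% target, all forms counted, 0.68 points under the same share as read.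

The numbers in the tables are simulated with constants of no real substance, and the scatter is random.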